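All runs were generated by integration on assumed constants; scatter was added.

**Minutes, on the row of five charges of J**

The chair opened with a pitfall: end readings of D across charges mean little if the flasks have not all finished. The dusk run still held 37.1 % of its J at 25.0 min.

| flask | J | remark | time |
|---|---|---|---|
| winter | 0.36 M | run made earlier |  |
| midnight | 0.84 M | run made earlier |  |
| dusk | 2.2 M | run made earlier |  |
| Tuesday's | 0.40 M |  | 25 min |
| Wednesday's | 0.60 M |  | 25 min |
| Friday's | 1.0 M |  | 25 min |
| Monday's | 1.5 M |  | 25 min |
| Thursday's | 2.0 M |  | 25 min |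

| run | time / min | D / % | J / % |
|---|---|---|---|
| winter | 5.00 | 21.3 | 56.6 |
| winter | 10.0 | 34.1 | 18.9 |
| winter | 15.0 | 39.4 | 1.8 |
| winter | 20.0 | 38.7 | 0 |
| winter | 25.0 | 37.5 | 0 |
| midnight | 2.00 | 4.4 | 91.7 |
| midnight | 6.00 | 8.2 | 70.9 |
| midnight | 12.0 | 11.7 | 39.3 |
| midnight | 20.0 | 20.4 | 7.2 |
| midnight | 25.0 | 21.1 | 0.9 |
| dusk | 5.00 | 0.9 | 88.6 |
| dusk | 10.0 | 1.0 | 75.3 |
| dusk | 15.0 | 1.5 | 62.8 |
| dusk | 20.0 | 2.3 | 49.3 |
| dusk | 25.0 | 2.7 | 37.1 |

(standard deviation of a reading: 0.5 percentage points)

- "hardly changes" means that all values lie within two and a half points (for a concentration: within two and a half percent of the largest)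

1. [D] at the end for Tuesday's, Wednesday's, Friday's, Monday's, Thursday's, in this order
2. the shape of the row from first to last (rises all the way / rises, then falls / falls, then rises / falls all the way / hardly changes)

The analyst asked what each end state must be, and how fast a flask gets there. In the midnight run, she reported, J fell almost in a straight line, near zero-order, from 70.9 % at 6.00 min to 7.2 % at 20.0 min. That is a drain of 0.0382 M/min. Over 25 min it clears 0.956 M. She named this the clearing charge, the amount of J that this drain uses up within the run.

She added a caution. The winter drain reads 0.0271 M/min and the dusk drain 0.0567 M/min, so she trusted her figure near the midnight charge.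

Winter and midnight were charged below the clearing charge, she argued, and they ended with 0.135 M and 0.177 M of D. Dusk, charged above it, ended with 0.0594 M. So she expected the row to turn near the clearing charge, and Friday's to stand highest.

The forecaster tabled 0.145 M, 0.165 M, 0.165 M, 0.1 M and 0.06 M, shape rises, then falls, holding that “D passes through a maximum near” 0.8 M. That put Friday's level with Wednesday's, where the analyst put Friday's on top.

**Result**

The flask gave 0.145 M, 0.167 M, 0.179 M, 0.121 M and 0.0756 M, shape rises, then falls, with Friday's highest.

    J → D, rate k1*[J]/(1 + ([J]/sat1)) (0.0510 M, k = 0.0100 /s)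
    D ⇌ Q (K = 0.680, k = 0.00330 /s)
    J + D → Z (k = 0.00760 /M/s)

The row turns at 0.91 M, close to the clearing charge of 0.956 M. Friday's kept 2.40 % of its J at the end, against the 4.45 % that its charge less the clearing charge gives. In Tuesday's, J became D and J with D became Z while J lasted, J went from 9.69 % at 12.5 min to 0 % at 25.0 min, and D went from 34.6 % to 36.1 % between the same times. In Thursday's the same two conversions still had J at 32.6 % at 25.0 min, and D stood at 3.78 %.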